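**Plan**

- Retrosynthesis: the C12 ester goes back to the methyl of an isopropenyl group, the C6 angelate to the free alcohol, the C4 carbinol to a C3=C4 alkene and the C1 carbinol to a C1 sulfone. The decalin is then cut in one stroke at C5–C10 and C1–C2 (retro-Diels–Alder) to an open-chain triene, which is cut at C8–C9 (acylation of a propargyl anion) and C6–C7 (aldol).
- Forward: aldol (C6–C7), ketone formation (C8–C9) and 1,3-syn reduction build the chain; alkyne carbometalation adds C14 and the sulfonyl-activated C1=C10 alkene. One intramolecular Diels–Alder reaction then makes the cyclohexene ring A (C10, C1, C2, C3, C4, C5) and, through the tether C6–C9, ring B in the same event; no ring is formed after it.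
- Enabling feature: ring A carries its substituents exactly where a [4+2] puts them. The quaternary C10 methyl and the C1 heteroatom come from a trisubstituted dienophile; the C4 methyl comes from a 2-methyl diene whose leftover C3=C4 alkene becomes the tertiary carbinol. Ring B bears three adjacent equatorial groups (C6–O, C7–C, C8–O) that sit on the tether and steer the cycloaddition.
- Stereochemistry: C6 and C7 from an auxiliary-controlled syn aldol; C8 from chelation-controlled 1,3-syn reduction; C5, C10 (trans fusion) from the cycloaddition; C1 from axial hydride delivery to the derived ketone; C4 from α-face epoxidation and hydride opening.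
- Endgame: site-selective silylation, angeloylation at C6, oxidation of the C12 methyl to the methyl ester, desilylation.

Key step: step 12

Assumption: (E)-3-methylpent-2-en-4-yn-1-ol and 3-methylbut-3-enoic acid are taken as purchasable; atom numbers C1–C15 follow eudesmane numbering throughout, and bicyclic intermediates are named on the eudesmane skeleton (5α-H, 7α-H, 10β-methyl).

**Step 1**
Reactants: 1 (S)-4-benzyloxazolidin-2-one; 2 3-methylbut-3-enoic acid
Product: 4 (S)-4-benzyl-3-(3-methylbut-3-enoyl)oxazolidin-2-one, via mixed pivalic anhydride 3 (not isolated)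
Conditions: 2, PivCl, Et3N, THF, −20 °C; then 1, LiCl, −20 °C → rt
Reagents that add atoms: none
Why: N-acylation of the oxazolidinone through the mixed pivalic anhydride (LiCl/Et3N variant) should give the imide under conditions mild enough to keep the β,γ-alkene out of conjugation.

**Step 2**
Reactants: 5 (E)-3-methylpent-2-en-4-yn-1-ol
Product: 6 (E)-3-methylpenta-2,4-dien-1-ol
Conditions: H2 (1 atm), Pd/CaCO3 poisoned with Pb(OAc)2 (Lindlar catalyst), quinoline, hexane/EtOAc, rt
Reagents that add atoms: none
Why: Lindlar semi-hydrogenation should reduce only the terminal alkyne to the vinyl group and leave the trisubstituted (E)-alkene and its geometry untouched.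

**Step 3**
Reactants: 6 (E)-3-methylpenta-2,4-dien-1-ol
Product: 7 (E)-3-methylpenta-2,4-dienal
Conditions: MnO2, CH2Cl2, rt
Reagents that add atoms: none
Why: MnO2 oxidation is selective for allylic alcohols and should give the (E)-dienal without over-oxidation or alkene isomerization.

**Step 4**
Reactants: 4 N-(3-methylbut-3-enoyl) imide; 7 (E)-3-methylpenta-2,4-dienal
Product: 9 syn-aldol imide (2S,3R in the acyl chain), via (Z)-dibutylboron enolate 8 (not isolated)
Conditions: 4, Bu2BOTf, iPr2NEt, CH2Cl2, −78 → 0 °C; then 7, −78 → 0 °C; pH 7 buffer, MeOH, H2O2, 0 °C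
Reagents that add atoms: none
Why: Evans syn aldol reaction: the (Z)-boron enolate adds to the aldehyde through a closed chair transition state on the face opposite the benzyl group of the auxiliary, which should set C7 and C6 (2S,3R in the acyl chain) in one step.

**Step 5**
Reactants: 9 syn-aldol imide
Product: 10 β-hydroxy Weinreb amide
Conditions: MeNHOMe·HCl, AlMe3, CH2Cl2, −20 → 0 °C
Reagents that add atoms: N,O-dimethylhydroxylamine hydrochloride, CNOC.Cl
Why: Weinreb amide formation by aluminium-amide transamination is standard for β-hydroxy imides, leaves both new stereocenters untouched and returns the auxiliary.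

**Step 6**
Reactants: 10 β-hydroxy Weinreb amide; 11 1-(trimethylsilyl)prop-1-yne
Product: 13 β-hydroxy β′,γ′-alkynyl ketone, via 3-lithio-1-(trimethylsilyl)propyne 12 (not isolated)
Conditions: 11, n-BuLi, TMEDA, THF, −78 → −20 °C; then 10, −78 → −40 °C; cold aq. NH4Cl
Reagents that add atoms: none
Why: Acylation of the silyl-capped propargyl lithium by the Weinreb amide (ketone synthesis through a stable chelated tetrahedral intermediate) should form the C8–C9 bond at the propargylic carbon without over-addition, the alkoxide formed first protecting the acidic C7–H.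

**Step 7**
Reactants: 13 β-hydroxy ketone
Product: 15 1,3-syn diol, via diethylboron chelate 14 (not isolated)
Conditions: Et2BOMe, THF/MeOH (4:1), −78 °C; NaBH4, −78 °C; then H2O2, aq. NaOH, 0 °C
Reagents that add atoms: none
Why: Narasaka–Prasad reduction: hydride attacks the six-membered diethylboron chelate of the β-hydroxy ketone from the axial direction, which should give the 1,3-syn diol and so set C8.

**Step 8**
Reactants: 15 1,3-syn diol
Product: 16 bis(triethylsilyl) ether
Conditions: TESOTf, 2,6-lutidine, CH2Cl2, −78 °C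
Reagents that add atoms: triethylsilyl trifluoromethanesulfonate, CC[Si](CC)(CC)OS(=O)(=O)C(F)(F)F
Why: Silyl ether formation with TESOTf and 2,6-lutidine should cap both secondary alcohols with non-chelating groups that later sit equatorial on the tether and come off under mild acid.

**Step 9**
Reactants: 16 bis(triethylsilyl) ether
Product: 17 terminal alkyne
Conditions: K2CO3 (cat.), MeOH, rt
Reagents that add atoms: none
Why: Base-catalysed methanolysis cleaves the alkynyl C–Si bond selectively, the triethylsilyl ethers being stable to K2CO3 in methanol.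

**Step 10**
Reactants: 17 terminal alkyne
Product: 19 (E)-vinyl iodide, via alkenyl(dimethyl)alane 18 (not isolated)
Conditions: AlMe3, (C5H5)2ZrCl2 (cat.), CH2Cl2, 0 °C → rt; then I2, THF, −30 °C
Reagents that add atoms: trimethylaluminium, C[Al](C)C; iodine, II
Why: Negishi carboalumination: zirconium-catalysed syn addition of a methyl–aluminium bond across the terminal alkyne puts the methyl group on C10 and aluminium on C1, and iodinolysis with retention should give the (E)-vinyl iodide while the alkenes stay untouched.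

**Step 11**
Reactants: 19 (E)-vinyl iodide
Product: 20 (E)-vinyl sulfone triene
Conditions: PhSO2Na, CuI (10 mol%), L-proline sodium salt (20 mol%), DMSO, 90 °C
Reagents that add atoms: sodium benzenesulfinate, [Na+].[O-]S(=O)c1ccccc1
Why: Copper-catalysed coupling of the vinyl iodide with the sulfinate salt (Ullmann-type C–S coupling) proceeds with retention of alkene geometry and should place the activating sulfonyl group on C1 cis to the C10 methyl.

**Step 12**
Reactants: 20 (E)-vinyl sulfone triene
Product: 21 1β-(phenylsulfonyl)-6α,8α-bis(triethylsilyloxy)eudesma-3,11-diene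
Conditions: toluene (0.01 M), BHT (cat.), 150 °C, sealed tube
Reagents that add atoms: none
Why: Thermal intramolecular Diels–Alder reaction: a concerted suprafacial [4+2] addition of the (E)-diene C5=C4–C3=C2 to the sulfonyl-activated (E)-alkene C1=C10, the closest known type being the cyclization of deca-1,7,9-trienes that carry a sulfonyl or nitro group on the dienophile terminus to trans-decalins. Ring A (C10, C1, C2, C3, C4, C5) is the cyclohexene made by the cycloaddition itself through the new bonds C5–C10 and C1–C2, and ring B (C5 to C10) closes in the same event in fused mode through the four-atom tether C6–C9. C10 and C5: the tether should adopt a chair in which the C6 and C8 silyloxy groups and the C7 isopropenyl group are all equatorial, which selects one diene face, and the endo orientation of the sulfonyl group (which also places the C10 methyl under the diene) leads to the trans fusion with 10β-methyl and 5α-H. C1: suprafacial addition keeps the sulfonyl group cis to the C10 methyl, as in the (E)-alkene. The step needs facial and endo selectivity, secured by the three equatorial tether substituents and the (E)-sulfonyl alkene, regioselectivity, fixed by the tether, and chemoselectivity, secured because the isopropenyl alkene is unactivated and too close to the diene to reach it.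

**Step 13**
Reactants: 21 bicyclic sulfone
Product: 23 6α,8α-bis(triethylsilyloxy)eudesma-3,11-dien-1-one, via α-lithio sulfone 22 (not isolated)
Conditions: n-BuLi, THF, −78 °C; Me3SiOOSiMe3, −78 °C; AcOH quench at −78 °C
Reagents that add atoms: bis(trimethylsilyl) peroxide, C[Si](C)(C)OO[Si](C)(C)C
Why: Oxidative desulfonylation: the α-sulfonyl carbanion is oxygenated by the silyl peroxide and the α-silyloxy sulfone collapses to the C1 ketone with loss of sulfinate, the cold acidic quench keeping the C3=C4 alkene out of conjugation.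

**Step 14**
Reactants: 23 β,γ-unsaturated ketone
Product: 24 3α,4α-epoxy-6α,8α-bis(triethylsilyloxy)eudesm-11-en-1-one
Conditions: mCPBA (1.05 equiv), NaHCO3, CH2Cl2, 0 °C
Reagents that add atoms: 3-chloroperbenzoic acid, O=C(OO)c1cccc(Cl)c1
Why: Prilezhaev epoxidation should take the electron-rich trisubstituted C3=C4 alkene before the hindered 1,1-disubstituted one and before any Baeyer–Villiger reaction, from the α face opposite the axial C10 methyl group.

**Step 15**
Reactants: 24 epoxy ketone
Product: 26 eudesm-11-ene-1β,4α,6α,8α-tetraol, via bis(triethylsilyl) diol 25 (not isolated)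
Conditions: LiAlH4, THF, −78 °C → reflux; Fieser work-up; then PPTS, MeOH, rt
Reagents that add atoms: none
Why: Hydride reduction: LiAlH4 attacks the C1 ketone along the axial α trajectory (equatorial 1β-alcohol) and opens the epoxide at the secondary carbon C3 so that the oxygen stays on C4 (4α-OH and 4β-methyl), and PPTS in methanol then removes both triethylsilyl groups.

**Step 16**
Reactants: 26 tetraol
Product: 27 1β,8α-bis(tert-butyldimethylsilyloxy)eudesm-11-ene-4α,6α-diol
Conditions: TBSCl (2.2 equiv), imidazole, DMF, 0 °C → rt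
Reagents that add atoms: tert-butyldimethylsilyl chloride, CC(C)(C)[Si](C)(C)Cl
Why: Silylation under kinetic control should take the two accessible secondary hydroxyls at C8 and C1 and leave the C6 hydroxyl (flanked by C5 and C7 and hydrogen-bonded to the C4 hydroxyl) and the tertiary C4 hydroxyl free.

**Step 17**
Reactants: 27 bis-silyl diol; 28 angelic acid
Product: 30 6α-angelate, via mixed trichlorobenzoic anhydride 29 (not isolated)
Conditions: 28, 2,4,6-Cl3C6H2COCl, Et3N, toluene, rt; then 27, 80 °C
Reagents that add atoms: none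
Why: Yamaguchi esterification through the 2,4,6-trichlorobenzoic mixed anhydride in toluene is the established way to transfer an angeloyl group without Z to E isomerization, and only the secondary C6 hydroxyl can react.

**Step 18**
Reactants: 30 6α-angelate
Product: 32 eudesm-11(13)-en-12-al, via allylic alcohol 31 (not isolated)
Conditions: SeO2 (cat.), t-BuOOH, CH2Cl2, rt; then MnO2, CH2Cl2, rt
Reagents that add atoms: tert-butyl hydroperoxide, CC(C)(C)OO; selenium dioxide, O=[Se]=O
Why: Selenium dioxide allylic oxidation (ene reaction followed by 2,3-sigmatropic shift) of the 1,1-disubstituted alkene goes to its methyl group rather than to the C7 methine, the conjugated angelate alkene is far less reactive, and MnO2 takes the allylic alcohol on to the enal.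

**Step 19**
Reactants: 32 enal
Product: 33 eudesm-11(13)-en-12-oic acid
Conditions: NaClO2, NaH2PO4, 2-methyl-2-butene, t-BuOH/H2O, 0 °C → rt
Reagents that add atoms: sodium chlorite, [Na+].[O-]Cl=O
Why: Pinnick oxidation converts the enal into the acrylic acid without touching the alkenes, the hypochlorite by-product being trapped by 2-methyl-2-butene.

**Step 20**
Reactants: 33 acrylic acid
Product: 34 methyl ester
Conditions: Me3SiCHN2, MeOH/toluene, 0 °C
Reagents that add atoms: (trimethylsilyl)diazomethane, C[Si](C)(C)C=[N+]=[N-]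
Why: Methylation of the carboxylic acid with trimethylsilyldiazomethane is fast and neutral, so the angelate and the silyl ethers should survive.

**Step 21**
Reactants: 34 bis-silyl methyl ester
Product: 35 methyl 6α-angeloyloxy-1β,4α,8α-trihydroxyeudesm-11(13)-en-12-oate (target)
Conditions: HF·pyridine, pyridine, THF, 0 °C → rt
Reagents that add atoms: none
Why: Fluoride-mediated silyl ether cleavage with pyridine-buffered HF·pyridine should free the C1 and C8 hydroxyls under near-neutral conditions that spare both unsaturated esters and do not promote lactonization of the C8 hydroxyl onto the ester.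

**Compound list**

1 | (S)-4-benzyloxazolidin-2-one | O=C1N[C@@H](Cc2ccccc2)CO1 | starting material
2 | 3-methylbut-3-enoic acid | C=C(C)CC(=O)O | starting material
3 | 3-methylbut-3-enoic pivalic anhydride (not isolated) | C=C(C)CC(=O)OC(=O)C(C)(C)C | intermediate
4 | (S)-4-benzyl-3-(3-methylbut-3-enoyl)oxazolidin-2-one | C=C(C)CC(=O)N1[C@@H](Cc2ccccc2)COC1=O | intermediate
5 | (E)-3-methylpent-2-en-4-yn-1-ol | C#C/C(C)=C/CO | starting material
6 | (E)-3-methylpenta-2,4-dien-1-ol | C=C/C(C)=C/CO | intermediate
7 | (E)-3-methylpenta-2,4-dienal | C=C/C(C)=C/C=O | intermediate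
8 | (Z)-dibutylboron enolate of imide 4 (not isolated) | C=C(C)/C=C(\OB(CCCC)CCCC)N1[C@@H](Cc2ccccc2)COC1=O | intermediate
9 | (S)-4-benzyl-3-[(2S,3R,4E)-3-hydroxy-5-methyl-2-(prop-1-en-2-yl)hepta-4,6-dienoyl]oxazolidin-2-one | C=C/C(C)=C/[C@@H](O)[C@H](C(C)=C)C(=O)N1[C@@H](Cc2ccccc2)COC1=O | intermediate
10 | (2S,3R,4E)-3-hydroxy-N-methoxy-N,5-dimethyl-2-(prop-1-en-2-yl)hepta-4,6-dienamide | C=C/C(C)=C/[C@@H](O)[C@H](C(C)=C)C(=O)N(C)OC | intermediate
11 | 1-(trimethylsilyl)prop-1-yne | CC#C[Si](C)(C)C | starting material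
12 | 3-lithio-1-(trimethylsilyl)prop-1-yne (not isolated) | [Li]CC#C[Si](C)(C)C | intermediate
13 | (5S,6R,7E)-6-hydroxy-8-methyl-5-(prop-1-en-2-yl)-1-(trimethylsilyl)deca-7,9-dien-1-yn-4-one | C=C/C(C)=C/[C@@H](O)[C@H](C(C)=C)C(=O)CC#C[Si](C)(C)C | intermediate
14 | O-diethylboryl chelate of ketone 13 (not isolated) | C=C/C(C)=C/[C@@H](OB(CC)CC)[C@H](C(C)=C)C(=O)CC#C[Si](C)(C)C | intermediate
15 | (4S,5R,6R,7E)-8-methyl-5-(prop-1-en-2-yl)-1-(trimethylsilyl)deca-7,9-dien-1-yne-4,6-diol | C=C/C(C)=C/[C@@H](O)[C@H](C(C)=C)[C@@H](O)CC#C[Si](C)(C)C | intermediate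
16 | 4,6-bis(triethylsilyl) ether of diol 15 | C=C/C(C)=C/[C@@H](O[Si](CC)(CC)CC)[C@H](C(C)=C)[C@@H](O[Si](CC)(CC)CC)CC#C[Si](C)(C)C | intermediate
17 | (4S,5R,6R,7E)-8-methyl-5-(prop-1-en-2-yl)-4,6-bis(triethylsilyloxy)deca-7,9-dien-1-yne | C=C/C(C)=C/[C@@H](O[Si](CC)(CC)CC)[C@H](C(C)=C)[C@@H](O[Si](CC)(CC)CC)CC#C | intermediate
18 | (E)-alkenyl(dimethyl)alane from 17 (not isolated) | C=C/C(C)=C/[C@@H](O[Si](CC)(CC)CC)[C@H](C(C)=C)[C@@H](O[Si](CC)(CC)CC)C/C(C)=C/[Al](C)C | intermediate
19 | (1E,4S,5R,6R,7E)-1-iodo-2,8-dimethyl-5-(prop-1-en-2-yl)-4,6-bis(triethylsilyloxy)deca-1,7,9-triene | C=C/C(C)=C/[C@@H](O[Si](CC)(CC)CC)[C@H](C(C)=C)[C@@H](O[Si](CC)(CC)CC)C/C(C)=C/I | intermediate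
20 | (1E,4S,5R,6R,7E)-2,8-dimethyl-1-(phenylsulfonyl)-5-(prop-1-en-2-yl)-4,6-bis(triethylsilyloxy)deca-1,7,9-triene | C=C/C(C)=C/[C@@H](O[Si](CC)(CC)CC)[C@H](C(C)=C)[C@@H](O[Si](CC)(CC)CC)C/C(C)=C/S(=O)(=O)c1ccccc1 | intermediate
21 | 1β-(phenylsulfonyl)-6α,8α-bis(triethylsilyloxy)eudesma-3,11-diene | CC(=C)[C@H]1[C@H](O[Si](CC)(CC)CC)[C@@H]2[C@@](C)(C[C@@H]1O[Si](CC)(CC)CC)[C@H](S(=O)(=O)c1ccccc1)CC=C2C | intermediate
22 | 1-lithio derivative of sulfone 21 (not isolated) | CC(=C)[C@H]1[C@H](O[Si](CC)(CC)CC)[C@@H]2[C@@](C)(C[C@@H]1O[Si](CC)(CC)CC)C([Li])(S(=O)(=O)c1ccccc1)CC=C2C | intermediate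
23 | 6α,8α-bis(triethylsilyloxy)eudesma-3,11-dien-1-one | CC(=C)[C@H]1[C@H](O[Si](CC)(CC)CC)[C@@H]2[C@@](C)(C[C@@H]1O[Si](CC)(CC)CC)C(=O)CC=C2C | intermediate
24 | 3α,4α-epoxy-6α,8α-bis(triethylsilyloxy)eudesm-11-en-1-one | CC(=C)[C@H]1[C@H](O[Si](CC)(CC)CC)[C@@H]2[C@@](C)(C[C@@H]1O[Si](CC)(CC)CC)C(=O)C[C@H]3O[C@@]23C | intermediate
25 | 6α,8α-bis(triethylsilyloxy)eudesm-11-ene-1β,4α-diol (not isolated) | CC(=C)[C@H]1[C@H](O[Si](CC)(CC)CC)[C@@H]2[C@@](C)(C[C@@H]1O[Si](CC)(CC)CC)[C@H](O)CC[C@@]2(C)O | intermediate
26 | eudesm-11-ene-1β,4α,6α,8α-tetraol | CC(=C)[C@H]1[C@H](O)[C@@H]2[C@@](C)(C[C@@H]1O)[C@H](O)CC[C@@]2(C)O | intermediate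
27 | 1β,8α-bis(tert-butyldimethylsilyloxy)eudesm-11-ene-4α,6α-diol | CC(=C)[C@H]1[C@H](O)[C@@H]2[C@@](C)(C[C@@H]1O[Si](C)(C)C(C)(C)C)[C@H](O[Si](C)(C)C(C)(C)C)CC[C@@]2(C)O | intermediate
28 | angelic acid, (Z)-2-methylbut-2-enoic acid | C/C=C(/C)C(=O)O | starting material
29 | angelic 2,4,6-trichlorobenzoic anhydride (not isolated) | C/C=C(/C)C(=O)OC(=O)c1c(Cl)cc(Cl)cc1Cl | intermediate
30 | 1β,8α-bis(tert-butyldimethylsilyloxy)-4α-hydroxyeudesm-11-en-6α-yl (Z)-2-methylbut-2-enoate | CC(=C)[C@H]1[C@H](OC(=O)/C(C)=C\C)[C@@H]2[C@@](C)(C[C@@H]1O[Si](C)(C)C(C)(C)C)[C@H](O[Si](C)(C)C(C)(C)C)CC[C@@]2(C)O | intermediate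
31 | 1β,8α-bis(tert-butyldimethylsilyloxy)-4α,12-dihydroxyeudesm-11(13)-en-6α-yl angelate (not isolated) | C=C(CO)[C@H]1[C@H](OC(=O)/C(C)=C\C)[C@@H]2[C@@](C)(C[C@@H]1O[Si](C)(C)C(C)(C)C)[C@H](O[Si](C)(C)C(C)(C)C)CC[C@@]2(C)O | intermediate
32 | 6α-angeloyloxy-1β,8α-bis(tert-butyldimethylsilyloxy)-4α-hydroxyeudesm-11(13)-en-12-al | C=C(C=O)[C@H]1[C@H](OC(=O)/C(C)=C\C)[C@@H]2[C@@](C)(C[C@@H]1O[Si](C)(C)C(C)(C)C)[C@H](O[Si](C)(C)C(C)(C)C)CC[C@@]2(C)O | intermediate
33 | 6α-angeloyloxy-1β,8α-bis(tert-butyldimethylsilyloxy)-4α-hydroxyeudesm-11(13)-en-12-oic acid | C=C(C(=O)O)[C@H]1[C@H](OC(=O)/C(C)=C\C)[C@@H]2[C@@](C)(C[C@@H]1O[Si](C)(C)C(C)(C)C)[C@H](O[Si](C)(C)C(C)(C)C)CC[C@@]2(C)O | intermediate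
34 | methyl 6α-angeloyloxy-1β,8α-bis(tert-butyldimethylsilyloxy)-4α-hydroxyeudesm-11(13)-en-12-oate | C=C(C(=O)OC)[C@H]1[C@H](OC(=O)/C(C)=C\C)[C@@H]2[C@@](C)(C[C@@H]1O[Si](C)(C)C(C)(C)C)[C@H](O[Si](C)(C)C(C)(C)C)CC[C@@]2(C)O | intermediate
35 | methyl 6α-angeloyloxy-1β,4α,8α-trihydroxyeudesm-11(13)-en-12-oate, (1R,4R,5S,6S,7R,8S,10R) | C=C(C(=O)OC)[C@H]1[C@H](OC(=O)/C(C)=C\C)[C@@H]2[C@@](C)(C[C@@H]1O)[C@H](O)CC[C@@]2(C)O | target

**Totals and risks**

Total step count: 21. Longest linear sequence: 20 steps (from 5 to 35, steps 2–21).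

Three steps most likely to fail:

Step 12. The thermal cycloaddition at a trisubstituted alkene that is activated only by a sulfonyl group may be slow, and the endo mode that gives the trans ring fusion may not dominate. The fallback replaces the sulfone by a Lewis-acid-activated enal. It sets out from vinyl iodide 19: iodine–lithium exchange (t-BuLi, Et2O, −78 °C) and trapping with DMF should give the (E)-enal F1. Et2AlCl (CH2Cl2, −78 → −20 °C) should then promote the intramolecular Diels–Alder reaction through the endo-formyl transition state to the trans-fused 1β-carbaldehyde F2. Condensation with morpholine (cat. TsOH, benzene, water removal) gives the morpholine enamine F3, and oxidative cleavage of the enamine alkene (O2, CuCl, MeCN) excises the extra carbon. The fallback comes back to the route at ketone 23.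

Step 16. Site selectivity among the C1, C6 and C8 hydroxyls may be lost during silylation. The fallback uses a temporary ring in place of kinetic selection. It sets out from tetraol 26: 2,2-dimethoxypropane and PPTS should tie the C4 and C6 hydroxyls, the only pair that can close a six-membered acetal, into the 4,6-acetonide F4. TBSOTf and 2,6-lutidine then silylate the two remaining hydroxyls to the bis-silyl acetonide F5, and PPTS in methanol removes the acetonide. The fallback comes back to the route at diol 27.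

Step 17. Acylation of the hindered C6 hydroxyl may be sluggish, and the activated angeloyl unit may isomerize from Z to E. The fallback builds the Z-alkene on a preformed ester. It sets out from diol 27: acylation with 2-[bis(2,2,2-trifluoroethoxy)phosphoryl]propanoic acid (DCC, DMAP, CH2Cl2) should give the phosphonopropionate F6. Still–Gennari olefination with acetaldehyde (KN(SiMe3)2, 18-crown-6, THF, −78 °C) then forms the (Z)-2-methylbut-2-enoate. The fallback comes back to the route at angelate 30.

**Further compounds**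

F1 | step 12 | (2E,4S,5R,6R,7E)-3,8-dimethyl-5-(prop-1-en-2-yl)-4,6-bis(triethylsilyloxy)deca-2,7,9-trienal | C=C/C(C)=C/[C@@H](O[Si](CC)(CC)CC)[C@H](C(C)=C)[C@@H](O[Si](CC)(CC)CC)C/C(C)=C/C=O
F2 | step 12 | 6α,8α-bis(triethylsilyloxy)eudesma-3,11-diene-1β-carbaldehyde | CC(=C)[C@H]1[C@H](O[Si](CC)(CC)CC)[C@@H]2[C@@](C)(C[C@@H]1O[Si](CC)(CC)CC)[C@H](C=O)CC=C2C
F3 | step 12 | morpholine enamine of aldehyde F2 (E/Z mixture at the exocyclic alkene) | CC(=C)[C@H]1[C@H](O[Si](CC)(CC)CC)[C@@H]2[C@@](C)(C[C@@H]1O[Si](CC)(CC)CC)C(=CN3CCOCC3)CC=C2C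
F4 | step 16 | 4α,6α-O-isopropylidene-eudesm-11-ene-1β,8α-diol | CC(=C)[C@H]1[C@H]3[C@@H]2[C@@](C)(C[C@@H]1O)[C@H](O)CC[C@@]2(C)OC(C)(C)O3
F5 | step 16 | 1β,8α-bis(tert-butyldimethylsilyloxy)-4α,6α-O-isopropylidene-eudesm-11-ene | CC(=C)[C@H]1[C@H]3[C@@H]2[C@@](C)(C[C@@H]1O[Si](C)(C)C(C)(C)C)[C@H](O[Si](C)(C)C(C)(C)C)CC[C@@]2(C)OC(C)(C)O3
F6 | step 17 | 1β,8α-bis(tert-butyldimethylsilyloxy)-4α-hydroxyeudesm-11-en-6α-yl 2-[bis(2,2,2-trifluoroethoxy)phosphoryl]propanoate | CC(=C)[C@H]1[C@H](OC(=O)C(C)P(=O)(OCC(F)(F)F)OCC(F)(F)F)[C@@H]2[C@@](C)(C[C@@H]1O[Si](C)(C)C(C)(C)C)[C@H](O[Si](C)(C)C(C)(C)C)CC[C@@]2(C)O
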